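**Retrosynthetic overview**
1. Target 28 comes from the octa-O-benzyl trimer 27 by hydrogenolysis. Trimer 27 is taken apart unit by unit from the bottom, each unit by the same two disconnections.
2. Lower ring C (O1–C2–C3–C4–C4a–C8a) is cut in a formal [3+3] sense at C4–C4a and O1–C2. This gives the dimer-borne 3-benzyloxy-2,4-dihydroxyphenyl group of 24 and the cis-epoxy aldehyde 5, which supplies C4–C3–C2 and ring B.
3. Enabling feature: in lower ring A, C4a is the only unsubstituted carbon ortho to a phenolic oxygen (O1), and it lies para to O7. The all-cis array C4(OH)–C3(OH)–C2(OAr) is what anti addition to the formyl group plus inversion at the benzylic carbon of a cis-2,3-epoxy aldehyde delivers.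
4. The interflavan bonds C4→C6 come from Friedel–Crafts capture of flavan-4-yl cations by the symmetric 2-O-benzylpyrogallol 12, so each ring A is attached before its ring C exists.
5. Ring order: upper ring C (step 8), middle ring C (step 11), lower ring C (step 14, last). All benzene rings are bought.

Key step: step 14

Remark on names: flavan numbering (O1, C2, C3, C4, C4a, C5–C8, C8a, primes for ring B) is used for every unit. "Upper, middle, lower" run from the unit without substituent at C6 to the unit with the 4-OH. "Epioritin" means (2R,3R)-2,3-cis-flavan-3,7,8,4'-tetraol. 4β is trans and 4α is cis to the 3-OH.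
Remark on the chemistry: the (S,S)-catalyst of step 2 is assumed to give the (2S,3S)-glycidate, by analogy with the established sense of induction for cis-cinnamates. If the sense were opposite, the (R,R)-catalyst would be used.

Step 1
Reactants: 1 4-(benzyloxy)benzaldehyde; 2 methyl bis(2,2,2-trifluoroethyl)phosphonoacetate
Product: 3 methyl (Z)-3-[4-(benzyloxy)phenyl]prop-2-enoate
Conditions: KN(SiMe3)2, 18-crown-6, THF, −78 °C
Reagents that add atoms: none
Why: Still–Gennari variant of the Horner–Wadsworth–Emmons olefination, in which the electron-poor phosphonate eliminates fast from the kinetic adduct and should give the Z-cinnamate needed for a cis-epoxide.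

Step 2
Reactants: 3 methyl (Z)-3-[4-(benzyloxy)phenyl]prop-2-enoate
Product: 4 methyl (2S,3S)-3-[4-(benzyloxy)phenyl]oxirane-2-carboxylate (cis)
Conditions: (S,S)-Mn(salen)Cl (6 mol %; salen = N,N'-bis(3,5-di-tert-butylsalicylidene)cyclohexane-1,2-diamine dianion), NaOCl (aq, pH 11.3), 4-phenylpyridine N-oxide (0.25 equiv), CH2Cl2, 4 °C
Reagents that add atoms: sodium hypochlorite [Na+].[O-]Cl
Why: Jacobsen–Katsuki epoxidation, for which cis-cinnamates are a privileged substrate class; the chiral oxo-manganese species sets both epoxide carbons by face-selective oxygen transfer, and any trans-epoxide from the stepwise pathway is removed by chromatography.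

Step 3
Reactants: 4 methyl (2S,3S)-3-[4-(benzyloxy)phenyl]oxirane-2-carboxylate
Product: 5 (2S,3S)-3-[4-(benzyloxy)phenyl]oxirane-2-carbaldehyde (cis)
Conditions: i-Bu2AlH (1.05 equiv), toluene, −78 °C; aq potassium sodium tartrate
Reagents that add atoms: none
Why: Low-temperature partial reduction of an ester, well known for glycidic esters; neither epoxide carbon is touched, so both stereocentres are carried over.

Step 4
Reactants: 6 resorcinol
Product: 7 1,3-bis(methoxymethoxy)benzene
Conditions: NaH, MOMCl, DMF, 0 °C → rt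
Reagents that add atoms: chloromethyl methyl ether COCCl
Why: Williamson-type O-alkylation of both phenoxides installs two groups that will direct metalation to the carbon between them.

Step 5
Reactants: 7 1,3-bis(methoxymethoxy)benzene
Product: 10 2,6-bis(methoxymethoxy)phenol, via 2-lithio arene 8 (not isolated), via dimethyl arylboronate 9 (not isolated)
Conditions: n-BuLi, THF, 0 °C → rt; B(OMe)3, −78 °C → rt; H2O2 (30 % aq), NaOH, 0 °C
Reagents that add atoms: hydrogen peroxide OO
Why: Directed ortho-metalation at C2, flanked by two coordinating OMOM groups, followed by borylation and basic peroxide oxidation (1,2-aryl shift from boron to oxygen), a standard arene hydroxylation that spares the acid-labile acetals.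

Step 6
Reactants: 10 2,6-bis(methoxymethoxy)phenol
Product: 11 2-(benzyloxy)-1,3-bis(methoxymethoxy)benzene
Conditions: BnBr, K2CO3, DMF, 60 °C
Reagents that add atoms: benzyl bromide BrCc1ccccc1
Why: Williamson etherification of the only free phenol.

Step 7
Reactants: 11 2-(benzyloxy)-1,3-bis(methoxymethoxy)benzene
Product: 12 2-(benzyloxy)benzene-1,3-diol
Conditions: HCl (cat.), MeOH, 50 °C
Reagents that add atoms: none
Why: Acid-catalysed transacetalisation removes both MOM groups and leaves the benzyl ether, giving a symmetric resorcinol-type nucleophile whose C4 and C6 are equivalent.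

Step 8
Reactants: 12 2-(benzyloxy)benzene-1,3-diol; 5 (2S,3S)-3-[4-(benzyloxy)phenyl]oxirane-2-carbaldehyde
Product: 15 (2R,3R,4R)-8-(benzyloxy)-2-[4-(benzyloxy)phenyl]chromane-3,4,7-triol, via titanium bis-phenolate 13 (not isolated), via epoxy carbinol 14 (not isolated)
Conditions: 12 (2.5 equiv), Ti(OiPr)4 (5 equiv), toluene, rt, i-PrOH stripped in vacuo; 5 (1 equiv), toluene–CH2Cl2, −20 °C → rt; aq NaHCO3, Celite
Reagents that add atoms: none
Why: Proposed new method: the aryloxytitanium binds the formyl oxygen of 5 and delivers the formyl carbon to the ortho carbon through a closed six-membered transition state (closest known type: ortho-specific, anti-selective hydroxyalkylation of triisopropoxytitanium phenolates by alpha-alkoxy aldehydes), attack on the polar Felkin–Anh/Cornforth conformer from the H3 side setting C4 with O4 anti to the epoxide oxygen, and the resulting titanium-bound 2,3-epoxy alcohol is opened at its distal benzylic carbon by the neighbouring aryloxide (closest known types: titanium-mediated C3-selective opening of 2,3-epoxy alcohols and 6-endo phenol/aryl-epoxide closure to flavan-3-ols), which inverts C2 and keeps C3 so that the cis-epoxide becomes the 2,3-cis-3,4-cis array, while the excess of symmetric 12 limits a second annulation.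

Step 9
Reactants: 15 (2R,3R,4R)-8-(benzyloxy)-2-[4-(benzyloxy)phenyl]chromane-3,4,7-triol
Product: 16 (2R,3R,4R)-7,8-bis(benzyloxy)-2-[4-(benzyloxy)phenyl]chromane-3,4-diol
Conditions: BnBr (1.1 equiv), K2CO3, DMF, rt
Reagents that add atoms: benzyl bromide BrCc1ccccc1
Why: Williamson etherification in which carbonate deprotonates only the phenolic 7-OH, so the 3,4-diol and all stereocentres stay untouched and the one aryloxide that could later direct a reaction to C6 of this unit is capped.

Step 10
Reactants: 16 (2R,3R,4R)-7,8-bis(benzyloxy)-2-[4-(benzyloxy)phenyl]chromane-3,4-diol; 12 2-(benzyloxy)benzene-1,3-diol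
Product: 18 (2R,3R,4S)-7,8-bis(benzyloxy)-4-[3-(benzyloxy)-2,4-dihydroxyphenyl]-2-[4-(benzyloxy)phenyl]chroman-3-ol, via flavan-4-yl cation 17 (not isolated)
Conditions: 12 (4 equiv), BF3·OEt2 (0.3 equiv), CH2Cl2–Et2O, −20 → 0 °C
Reagents that add atoms: none
Why: Friedel–Crafts alkylation of a phenol by a flavan-4-yl cation, the classical interflavan bond formation: the cation is stabilised by O7 (para) and O1 (ortho), the arene adds to the β face anti to the axial 3-OH of the 2,3-cis series (3,4-trans, C4 set by substrate control), the equivalence of C4 and C6 in 12 allows one regioisomer only, and the excess of 12 suppresses double alkylation.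

Step 11
Reactants: 18 (2R,3R,4S)-7,8-bis(benzyloxy)-4-[3-(benzyloxy)-2,4-dihydroxyphenyl]-2-[4-(benzyloxy)phenyl]chroman-3-ol; 5 (2S,3S)-3-[4-(benzyloxy)phenyl]oxirane-2-carbaldehyde
Product: 21 penta-O-benzyl dimer with free lower 7-OH (epioritin-(4β→6)-epioritin-4α-ol skeleton), via titanium bis-phenolate 19 (not isolated), via epoxy carbinol 20 (not isolated)
Conditions: Ti(OiPr)4 (3.3 equiv), toluene, rt, i-PrOH stripped in vacuo; 5 (1.3 equiv), toluene–CH2Cl2, −20 °C → rt; aq NaHCO3, Celite
Reagents that add atoms: none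
Why: Proposed new method: the same titanium-templated domino as in step 8 (aryloxytitanium-directed ortho-hydroxyalkylation, then metal-assisted 6-endo opening of the resulting 2,3-epoxy alcohol at benzylic C2, closest known types as named there), now regiospecific because 18 has a single unsubstituted carbon ortho to an aryloxide, with C4 set by polar Felkin–Anh/Cornforth attack, C3 carried from 5 and C2 set by inversion.

Step 12
Reactants: 21 penta-O-benzyl dimer with free lower 7-OH
Product: 22 hexa-O-benzyl dimer 3,4-diol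
Conditions: BnBr (1.1 equiv), K2CO3, DMF, rt
Reagents that add atoms: benzyl bromide BrCc1ccccc1
Why: Williamson etherification of the only phenol, leaving the three aliphatic hydroxyl groups and all stereocentres untouched.

Step 13
Reactants: 22 hexa-O-benzyl dimer 3,4-diol; 12 2-(benzyloxy)benzene-1,3-diol
Product: 24 hepta-O-benzyl dimer carrying a 4β-[3-(benzyloxy)-2,4-dihydroxyphenyl] group on the lower unit, via dimeric flavan-4-yl cation 23 (not isolated)
Conditions: 12 (4 equiv), BF3·OEt2 (0.3 equiv), CH2Cl2–Et2O, −20 → 0 °C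
Reagents that add atoms: none
Why: Friedel–Crafts alkylation as in step 10: only the C4–OH of the diol unit can ionise, the strongly nucleophilic free resorcinol ring outcompetes all benzylated arenes, and β-face attack anti to the axial 3-OH sets the new C4 as 3,4-trans.

Step 14
Reactants: 24 hepta-O-benzyl dimer carrying a 4β-[3-(benzyloxy)-2,4-dihydroxyphenyl] group; 5 (2S,3S)-3-[4-(benzyloxy)phenyl]oxirane-2-carbaldehyde
Product: 27 octa-O-benzyl trimer with free lower 7-OH, via titanium bis-phenolate 25 (not isolated), via epoxy carbinol 26 (not isolated)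
Conditions: Ti(OiPr)4 (4.4 equiv), toluene, rt, i-PrOH stripped in vacuo; 5 (1.5 equiv), toluene–CH2Cl2, −20 °C → rt; aq NaHCO3, Celite
Reagents that add atoms: none
Why: Proposed new method: ligand exchange gives the aryloxytitanium species 25, the tetravalent titanium on O1 binds the formyl oxygen of 5, C4a attacks through a closed six-membered transition state to give the titanium-bound epoxy carbinol 26, and O1 then opens the epoxide at benzylic C2. The closest known reaction types are the ortho-specific, anti-selective hydroxyalkylation of triisopropoxytitanium phenolates by alpha-alkoxy aldehydes, the titanium-mediated C3-selective opening of 2,3-epoxy alcohols and the 6-endo phenol/aryl-epoxide cyclisation used for flavan-3-ols; new is their union in one flask on an epoxy aldehyde. Lower ring C is built in a formal [3+3] manner and the ring-closing event is a 6-endo-tet attack of O1 on C2, preferred over 5-exo attack on C3 because C2 is para-alkoxybenzylic and is the distal carbon of the O4–Ti–O3 chelate. C4 (R, 4α-OH) is set by polar Felkin–Anh/Cornforth attack on the aldehyde face flanked by H3, the other face being covered by the cis-aryl epoxide; C3 (R) is carried unchanged from 5; C2 (R) arises by inversion of the (S)-benzylic epoxide carbon, so reagent control by 5 overrides the remote stereocentres of 24. The step needs site selectivity among five skeletal arenes and four hydroxyl groups, secured because only lower ring A bears aryloxides, C4a is its only unsubstituted ortho carbon (O7 is flanked by substituted C6 and C8) and is also para to O7, and the formyl group keeps the epoxide of 5 inert until the C–C bond exists. One operation thus brings in ring B and C2–C4 and makes two bonds, one ring and three stereocentres without any change of protecting groups.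

Step 15
Reactants: 27 octa-O-benzyl trimer with free lower 7-OH
Product: 28 epioritin-(4β→6)-epioritin-(4β→6)-epioritin-4α-ol (target)
Conditions: H2 (1 atm), Pd(OH)2/C, THF–MeOH–H2O, rt, stopped at full debenzylation
Reagents that add atoms: none
Why: Hydrogenolysis of the eight aryl benzyl ethers, the standard last step for benzylated proanthocyanidins; in a neutral medium these O–CH2Ph bonds should cleave faster than the secondary benzylic C4–OH, C2–O1 and C4–aryl bonds, and no stereocentre is involved.

**Compound list**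
1 | 4-(benzyloxy)benzaldehyde | O=Cc1ccc(OCc2ccccc2)cc1 | starting material
2 | methyl bis(2,2,2-trifluoroethyl)phosphonoacetate | COC(=O)CP(=O)(OCC(F)(F)F)OCC(F)(F)F | starting material
3 | methyl (Z)-3-[4-(benzyloxy)phenyl]prop-2-enoate | COC(=O)/C=C\c1ccc(OCc2ccccc2)cc1 | intermediate
4 | methyl (2S,3S)-3-[4-(benzyloxy)phenyl]oxirane-2-carboxylate (cis) | COC(=O)[C@H]1O[C@H]1c1ccc(OCc2ccccc2)cc1 | intermediate
5 | (2S,3S)-3-[4-(benzyloxy)phenyl]oxirane-2-carbaldehyde (cis) | O=C[C@H]1O[C@H]1c1ccc(OCc2ccccc2)cc1 | intermediate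
6 | resorcinol | Oc1cccc(O)c1 | starting material
7 | 1,3-bis(methoxymethoxy)benzene | COCOc1cccc(OCOC)c1 | intermediate
8 | 2-lithio-1,3-bis(methoxymethoxy)benzene | [Li]c1c(OCOC)cccc1OCOC | intermediate
9 | dimethyl [2,6-bis(methoxymethoxy)phenyl]boronate | COCOc1cccc(OCOC)c1B(OC)OC | intermediate
10 | 2,6-bis(methoxymethoxy)phenol | COCOc1cccc(OCOC)c1O | intermediate
11 | 2-(benzyloxy)-1,3-bis(methoxymethoxy)benzene | COCOc1cccc(OCOC)c1OCc1ccccc1 | intermediate
12 | 2-(benzyloxy)benzene-1,3-diol | Oc1cccc(O)c1OCc1ccccc1 | intermediate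
13 | bis(triisopropoxytitanium) phenolate of 12 | CC(C)O[Ti](OC(C)C)(OC(C)C)Oc1cccc(O[Ti](OC(C)C)(OC(C)C)OC(C)C)c1OCc1ccccc1 | intermediate
14 | (R)-[3-(benzyloxy)-2,4-dihydroxyphenyl][(2R,3S)-3-[4-(benzyloxy)phenyl]oxiran-2-yl]methanol, cis-epoxide, held as its titanium alkoxide and drawn protonated | O[C@H](c1ccc(O)c(OCc2ccccc2)c1O)[C@H]1O[C@H]1c1ccc(OCc2ccccc2)cc1 | intermediate
15 | (2R,3R,4R)-8-(benzyloxy)-2-[4-(benzyloxy)phenyl]chromane-3,4,7-triol (2,3-cis-3,4-cis) | Oc1ccc2c(c1OCc1ccccc1)O[C@H](c1ccc(OCc3ccccc3)cc1)[C@H](O)[C@@H]2O | intermediate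
16 | (2R,3R,4R)-7,8-bis(benzyloxy)-2-[4-(benzyloxy)phenyl]chromane-3,4-diol | c1ccccc1COc1ccc2c(c1OCc1ccccc1)O[C@H](c1ccc(OCc3ccccc3)cc1)[C@H](O)[C@@H]2O | intermediate
17 | (2R,3R)-flavan-4-yl cation from 16 | c1ccccc1COc1ccc2c(c1OCc1ccccc1)O[C@H](c1ccc(OCc3ccccc3)cc1)[C@H](O)[CH+]2 | intermediate
18 | (2R,3R,4S)-7,8-bis(benzyloxy)-4-[3-(benzyloxy)-2,4-dihydroxyphenyl]-2-[4-(benzyloxy)phenyl]chroman-3-ol (2,3-cis-3,4-trans, 4β-aryl) | c1ccccc1COc1ccc([C@H]2Oc3c(ccc(OCc4ccccc4)c3OCc3ccccc3)[C@H](c3ccc(O)c(OCc4ccccc4)c3O)[C@H]2O)cc1 | intermediate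
19 | bis(triisopropoxytitanium) phenolate of 18 (the 3-OH also exchanges with titanium; drawn free) | c1ccccc1COc1ccc([C@H]2Oc3c(ccc(OCc4ccccc4)c3OCc3ccccc3)[C@H](c3ccc(O[Ti](OC(C)C)(OC(C)C)OC(C)C)c(OCc4ccccc4)c3O[Ti](OC(C)C)(OC(C)C)OC(C)C)[C@H]2O)cc1 | intermediate
20 | 18 carrying, ortho to the 4-OH of its dihydroxyphenyl ring, the (R)-hydroxy[(2R,3S)-cis-3-(4-benzyloxyphenyl)oxiranyl]methyl group; held on titanium, drawn protonated | c1ccccc1COc1ccc([C@H]2Oc3c(ccc(OCc4ccccc4)c3OCc3ccccc3)[C@H](c3cc([C@@H](O)[C@H]4O[C@H]4c4ccc(OCc5ccccc5)cc4)c(O)c(OCc4ccccc4)c3O)[C@H]2O)cc1 | intermediate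
21 | penta-O-benzyl dimer: 7,8,4'-tri-O-benzylepioritin joined 4β→6 to 8,4'-di-O-benzylepioritin-4α-ol (both units 2R,3R; lower 3,4-cis diol; lower 7-OH free) | c1ccccc1COc1ccc([C@H]2Oc3c(ccc(OCc4ccccc4)c3OCc3ccccc3)[C@H](c3cc4c(c(OCc5ccccc5)c3O)O[C@H](c3ccc(OCc5ccccc5)cc3)[C@H](O)[C@@H]4O)[C@H]2O)cc1 | intermediate
22 | hexa-O-benzyl dimer: 21 with the lower O7 benzylated | c1ccccc1COc1ccc([C@H]2Oc3c(ccc(OCc4ccccc4)c3OCc3ccccc3)[C@H](c3cc4c(c(OCc5ccccc5)c3OCc3ccccc3)O[C@H](c3ccc(OCc5ccccc5)cc3)[C@H](O)[C@@H]4O)[C@H]2O)cc1 | intermediate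
23 | dimeric flavan-4-yl cation from 22 (charge at C4 of the lower unit) | c1ccccc1COc1ccc([C@H]2Oc3c(ccc(OCc4ccccc4)c3OCc3ccccc3)[C@H](c3cc4c(c(OCc5ccccc5)c3OCc3ccccc3)O[C@H](c3ccc(OCc5ccccc5)cc3)[C@H](O)[CH+]4)[C@H]2O)cc1 | intermediate
24 | hepta-O-benzyl dimer: hexa-O-benzyl epioritin-(4β→6)-epioritin whose second unit bears a 4β-[3-(benzyloxy)-2,4-dihydroxyphenyl] group (both units 2R,3R, both 3,4-trans) | c1ccccc1COc1ccc([C@H]2Oc3c(ccc(OCc4ccccc4)c3OCc3ccccc3)[C@H](c3cc4c(c(OCc5ccccc5)c3OCc3ccccc3)O[C@H](c3ccc(OCc5ccccc5)cc3)[C@H](O)[C@H]4c3ccc(O)c(OCc4ccccc4)c3O)[C@H]2O)cc1 | intermediate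
25 | bis(triisopropoxytitanium) phenolate of 24 (the two 3-OH groups also exchange with titanium; drawn free) | c1ccccc1COc1ccc([C@H]2Oc3c(ccc(OCc4ccccc4)c3OCc3ccccc3)[C@H](c3cc4c(c(OCc5ccccc5)c3OCc3ccccc3)O[C@H](c3ccc(OCc5ccccc5)cc3)[C@H](O)[C@H]4c3ccc(O[Ti](OC(C)C)(OC(C)C)OC(C)C)c(OCc4ccccc4)c3O[Ti](OC(C)C)(OC(C)C)OC(C)C)[C@H]2O)cc1 | intermediate
26 | 24 carrying at the future C4a the (R)-hydroxy[(2R,3S)-cis-3-(4-benzyloxyphenyl)oxiranyl]methyl group; held on titanium, drawn protonated | c1ccccc1COc1ccc([C@H]2Oc3c(ccc(OCc4ccccc4)c3OCc3ccccc3)[C@H](c3cc4c(c(OCc5ccccc5)c3OCc3ccccc3)O[C@H](c3ccc(OCc5ccccc5)cc3)[C@H](O)[C@H]4c3cc([C@@H](O)[C@H]4O[C@H]4c4ccc(OCc5ccccc5)cc4)c(O)c(OCc4ccccc4)c3O)[C@H]2O)cc1 | intermediate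
27 | octa-O-benzyl trimer: benzyl ethers on O7, O8, O4' of the upper and middle units and on O8, O4' of the lower unit; every unit 2R,3R (2,3-cis); both interflavan bonds 4β→6 (3,4-trans); lower unit 4α-OH (3,4-cis), 7-OH free | c1ccccc1COc1ccc([C@H]2Oc3c(ccc(OCc4ccccc4)c3OCc3ccccc3)[C@H](c3cc4c(c(OCc5ccccc5)c3OCc3ccccc3)O[C@H](c3ccc(OCc5ccccc5)cc3)[C@H](O)[C@H]4c3cc4c(c(OCc5ccccc5)c3O)O[C@H](c3ccc(OCc5ccccc5)cc3)[C@H](O)[C@@H]4O)[C@H]2O)cc1 | intermediate
28 | epioritin-(4β→6)-epioritin-(4β→6)-epioritin-4α-ol (upper 2R,3R,4S; middle 2R,3R,4S; lower 2R,3R,4R) | Oc1ccc([C@H]2Oc3c(ccc(O)c3O)[C@H](c3cc4c(c(O)c3O)O[C@H](c3ccc(O)cc3)[C@H](O)[C@H]4c3cc4c(c(O)c3O)O[C@H](c3ccc(O)cc3)[C@H](O)[C@@H]4O)[C@H]2O)cc1 | target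

**Step count**
Total step count: 15.
Longest linear sequence: 12 steps (resorcinol 6 to 28, steps 4–15). The arm to 5 (steps 1–3) is made once and used three times.

**Steps most likely to fail**

Step 14.
- What may go wrong: on the crowded, poly-titanated substrate the C–C bond formation may be slow.
- What may go wrong: once the epoxy carbinol exists, the para-benzyloxybenzylic C2–O bond may ionise before O1 arrives. That would erode the inversion at C2 (drift toward the 2,3-trans series) or open the way to 5-exo closure.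
- Fallback: it uses known anionic chemistry, still closes the same ring last, sets out from 24 (with 5) and comes back at 27. Compound 24 is brominated with NBS (1 equiv, CH2Cl2–MeCN, −40 °C) at the only carbon ortho to a free phenol to give the aryl bromide F1. All four hydroxyl groups are silylated (TBSOTf, 2,6-lutidine) to give the tetrakis-silyl ether F2. Bromine–lithium exchange (n-BuLi, THF, −78 °C) and addition of the aryllithium to 5 under polar Felkin–Anh control gives the silylated epoxy carbinol F3, from which any C4 epimer is separated. TBAF in THF then frees the O1 phenoxide, which closes the ring by SN2-type 6-endo opening under basic conditions, and strips the remaining silyl groups to give 27.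

Step 11.
- What may go wrong: titanium may be sequestered in unreactive chelates or aggregates by the neighbouring 3-OH and the hindered O7, so the aldehyde is consumed by slow hydride transfer from isopropoxide instead of by arylation.
- Fallback: this is the classical interflavan coupling, and the lower ring of the trimer is still made last in step 14. It sets out from 16 and 15 and comes back at 21. Diol 16 is thiolysed (BnSH, catalytic BF3·OEt2, CH2Cl2, 0 °C) to the 4β-benzylsulfanyl flavan-3-ol F4. The thioether is then activated selectively with the thiophilic salt AgBF4 (THF, 0 °C) in the presence of excess 15. C6 of 15 (ortho to the free 7-OH, para to O1) captures the cation from the β face, while its own 4α-OH is not ionised under these conditions, giving 21.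

Step 8.
- What may go wrong: a second annulation may occur at the other aryloxide of the small symmetric phenolate.
- What may go wrong: facial selectivity at the aldehyde may be insufficient when the aryl partner is unhindered.
- Fallback: it uses stepwise known chemistry, sets out from 12 (with 5) and comes back at 15. Monobromination of 12 (NBS, 1 equiv, CH2Cl2–MeCN, −40 °C) gives 4-bromo-2-(benzyloxy)benzene-1,3-diol F5. Silylation (TBSCl, imidazole, DMF) gives the bis-silyl ether F6. Bromine–lithium exchange (n-BuLi, THF, −78 °C) and addition to 5 gives the epoxy carbinol F7. TBAF releases the phenoxide, which closes the ring with inversion at C2 to give 15.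

**Further compounds**
F1 | step 14 | 24 brominated at the carbon ortho to the 4-OH of its dihydroxyphenyl ring (future C4a) | c1ccccc1COc1ccc([C@H]2Oc3c(ccc(OCc4ccccc4)c3OCc3ccccc3)[C@H](c3cc4c(c(OCc5ccccc5)c3OCc3ccccc3)O[C@H](c3ccc(OCc5ccccc5)cc3)[C@H](O)[C@H]4c3cc(Br)c(O)c(OCc4ccccc4)c3O)[C@H]2O)cc1
F2 | step 14 | tetrakis(tert-butyldimethylsilyl) ether of F1 (both 3-OH groups and both phenols) | c1ccccc1COc1ccc([C@H]2Oc3c(ccc(OCc4ccccc4)c3OCc3ccccc3)[C@H](c3cc4c(c(OCc5ccccc5)c3OCc3ccccc3)O[C@H](c3ccc(OCc5ccccc5)cc3)[C@H](O[Si](C)(C)C(C)(C)C)[C@H]4c3cc(Br)c(O[Si](C)(C)C(C)(C)C)c(OCc4ccccc4)c3O[Si](C)(C)C(C)(C)C)[C@H]2O[Si](C)(C)C(C)(C)C)cc1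
F3 | step 14 | F2 with bromine replaced by the (R)-hydroxy[(2R,3S)-cis-3-(4-benzyloxyphenyl)oxiranyl]methyl group | c1ccccc1COc1ccc([C@H]2Oc3c(ccc(OCc4ccccc4)c3OCc3ccccc3)[C@H](c3cc4c(c(OCc5ccccc5)c3OCc3ccccc3)O[C@H](c3ccc(OCc5ccccc5)cc3)[C@H](O[Si](C)(C)C(C)(C)C)[C@H]4c3cc([C@@H](O)[C@H]4O[C@H]4c4ccc(OCc5ccccc5)cc4)c(O[Si](C)(C)C(C)(C)C)c(OCc4ccccc4)c3O[Si](C)(C)C(C)(C)C)[C@H]2O[Si](C)(C)C(C)(C)C)cc1
F4 | step 11 | 4β-(benzylsulfanyl)-7,8-bis(benzyloxy)-2-[4-(benzyloxy)phenyl]chroman-3-ol (2,3-cis-3,4-trans, 2R) | c1ccccc1COc1ccc([C@H]2Oc3c(ccc(OCc4ccccc4)c3OCc3ccccc3)[C@H](SCc3ccccc3)[C@H]2O)cc1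
F5 | step 8 | 4-bromo-2-(benzyloxy)benzene-1,3-diol | Oc1ccc(Br)c(O)c1OCc1ccccc1
F6 | step 8 | 2-(benzyloxy)-4-bromo-1,3-bis(tert-butyldimethylsilyloxy)benzene | CC(C)(C)[Si](C)(C)Oc1ccc(Br)c(O[Si](C)(C)C(C)(C)C)c1OCc1ccccc1
F7 | step 8 | (R)-[3-(benzyloxy)-2,4-bis(tert-butyldimethylsilyloxy)phenyl][(2R,3S)-cis-3-[4-(benzyloxy)phenyl]oxiran-2-yl]methanol | O[C@H](c1ccc(O[Si](C)(C)C(C)(C)C)c(OCc2ccccc2)c1O[Si](C)(C)C(C)(C)C)[C@H]1O[C@H]1c1ccc(OCc2ccccc2)cc1
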